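**Retrosynthetic overview**
1. Target 5 is a C2-symmetric, fully substituted 2,2'-bipyrrole. The central C2–C2' bond is cut last, giving two molecules of 2,3,4-tribromo-1-methylpyrrole 4 (oxidative C–H/C–H dehydrodimerisation, the new step).
2. 4 comes from tetrabromide 2 by removing one α-bromine (Br/Mg exchange, then protonation).
3. 2 comes from commercial 1-methylpyrrole 1 by fourfold NBS bromination.
4. No ring is built: both pyrrole rings come intact from 1, and all six C–Br bonds are in place before the rings are joined.

Assumption: the SMILES has no stereodescriptor and the molecule has no stereocentre; the hindered 2,2'-axis is treated as unspecified, so the target is made as drawn (racemic about the axis if it is configurationally stable).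

**Step 1**
Reactants: 1 1-methyl-1H-pyrrole
Product: 2 2,3,4,5-tetrabromo-1-methyl-1H-pyrrole
Conditions: NBS (4.2 equiv), THF, −78 °C → rt, dark
Reagents that add atoms: N-bromosuccinimide (NBS), O=C1CCC(=O)N1Br
Why: Electrophilic aromatic bromination (SEAr) of the π-excessive pyrrole runs to completion at all four ring carbons (α before β), and NBS releases neutral succinimide rather than HBr, so the acid-sensitive ring is not polymerised; no stereocentre is formed.

**Step 2**
Reactants: 2 2,3,4,5-tetrabromo-1-methyl-1H-pyrrole
Product: 4 2,3,4-tribromo-1-methyl-1H-pyrrole, via tribromopyrrolylmagnesium chloride 3 (not isolated)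
Conditions: iPrMgCl·LiCl (1.05 equiv), THF, −40 °C; then sat. aq NH4Cl
Reagents that add atoms: isopropylmagnesium chloride–lithium chloride, CC(C)[Mg]Cl.[Li+].[Cl-] (supplies the Mg and Cl of 3; 4 itself gains only hydrogen)
Why: Bromine–magnesium exchange is selective for an α-C–Br bond (carbanion stabilised by the ring nitrogen and the adjacent bromine) and stops after one exchange with one equivalent because 3 is far less electrophilic than 2; protonation of 3 gives 4, and no stereocentre is formed.

**Step 3**
Reactants: 4 2,3,4-tribromo-1-methyl-1H-pyrrole (two molecules, one for each half of 5)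
Product: 5 3,3',4,4',5,5'-hexabromo-1,1'-dimethyl-1H,1'H-2,2'-bipyrrole
Conditions: PhI(OCOCF3)2 (0.55 equiv), BF3·OEt2 (1.1 equiv), CH2Cl2, −40 → −10 °C
Reagents that add atoms: none
Why: Proposed new method: bio-inspired oxidative C–H/C–H dehydrodimerisation of a perbrominated pyrrole. The BF3-activated trivalent-iodine oxidant removes one electron from 4; the radical cation (spin density on the α-carbons) is attacked by the only unsubstituted ring carbon (C5) of a second molecule of 4; loss of a second electron and two protons rearomatises to 5. Because 5 has no ring C–H left, the coupling is self-terminating (no oligomers), and no low-valent transition metal is present to insert into the six C–Br bonds. The closest known reaction type is the hypervalent-iodine/Lewis-acid oxidative biaryl homocoupling of hindered alkylarenes, thiophenes and unhalogenated N-substituted pyrroles; it has not been shown for a polybromopyrrole or for a tetra-ortho-substituted 2,2'-bipyrrole. No stereocentre is set, and the hindered axis forms without control.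

**Compound list**
1 | 1-methyl-1H-pyrrole | Cn1cccc1 | starting material
2 | 2,3,4,5-tetrabromo-1-methyl-1H-pyrrole | Cn1c(Br)c(Br)c(Br)c1Br | intermediate
3 | (3,4,5-tribromo-1-methyl-1H-pyrrol-2-yl)magnesium chloride (LiCl-complexed in THF, not isolated) | Cn1c(Br)c(Br)c(Br)c1[Mg]Cl | intermediate
4 | 2,3,4-tribromo-1-methyl-1H-pyrrole | Cn1cc(Br)c(Br)c1Br | intermediate
5 | 3,3',4,4',5,5'-hexabromo-1,1'-dimethyl-1H,1'H-2,2'-bipyrrole | Cn1c(Br)c(Br)c(Br)c1-c1c(Br)c(Br)c(Br)n1C | target

**Totals**
Total step count: 3. Longest linear sequence: 3 (1 → 2 → 4 → 5).

**Steps most likely to fail, with fallbacks**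

Risk 1, step 3 (the proposed new dehydrodimerisation). Possible failure modes:
- 4 is trapped as a stable pyrrolyl(phenyl)iodonium salt instead of coupling.
- The acidic medium causes bromine transfer between molecules of 4, giving 2 plus dibromopyrroles.
- The hindered radical cation is captured by trifluoroacetate.

The fallback uses only known chemistry; it sets out from 1 and comes back at 5. Compound 1 is lithiated at C2 (nBuLi, TMEDA, hexane, rt) to (1-methyl-1H-pyrrol-2-yl)lithium F1. F1 is oxidatively homocoupled with anhydrous CuCl2 (THF, −78 °C → rt) to 1,1'-dimethyl-1H,1'H-2,2'-bipyrrole F2. Exhaustive electrophilic bromination of the electron-rich bipyrrole F2 with NBS (6.2 equiv, THF, −78 °C → rt) then fills all six ring positions and gives 5. Here the C2–C2' bond is made before any bromine is introduced, so the oxidative coupling of a polybrominated ring is avoided altogether.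

Risk 2, step 2. Compound 4 is an α-bromopyrrole with a free α-position and may be light- and acid-sensitive, so it may not survive isolation and storage in good yield; over-exchange would also erode it. The fallback sets out from 2 and comes back at 5 without isolating 4. Compound 2 is converted into Grignard reagent 3 exactly as above, and the cold solution is treated with anhydrous CuCl2 (1.1 equiv, THF, −78 → 0 °C). Copper-mediated oxidative homocoupling of the aryl Grignard then forms the C2–C2' bond directly from the carbon–magnesium bond. No compound outside the compound list is made (F0). This reaction type is standard for aryl Grignard reagents but is untested on this substrate.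

Risk 3, step 1. The fourth, slowest β-bromination may stall at the tribromide or be overtaken by oxidative decomposition of the partly brominated pyrroles. The fallback sets out from 1 and comes back at 2, introducing the last bromine through a carbanion instead of by SEAr.
- Compound 1 is brominated only as far as 2,3,5-tribromo-1-methyl-1H-pyrrole F3 (NBS 3.0 equiv, THF, −78 °C).
- The single remaining ring C–H of F3, flanked by two bromines and therefore acidic, is magnesiated with TMPMgCl·LiCl (THF, −40 °C) to (2,4,5-tribromo-1-methyl-1H-pyrrol-3-yl)magnesium chloride F4.
- F4 is quenched with BrCl2C–CCl2Br to give 2.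

**Further compounds**
F1 | step 3 | (1-methyl-1H-pyrrol-2-yl)lithium | [Li]c1cccn1C
F2 | step 3 | 1,1'-dimethyl-1H,1'H-2,2'-bipyrrole | Cn1cccc1-c1cccn1C
F0 | step 2 | none | none
F3 | step 1 | 2,3,5-tribromo-1-methyl-1H-pyrrole | Cn1c(Br)cc(Br)c1Br
F4 | step 1 | (2,4,5-tribromo-1-methyl-1H-pyrrol-3-yl)magnesium chloride | Cl[Mg]c1c(Br)n(C)c(Br)c1Br
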